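**Retrosynthetic overview**
1. Ring C is closed last: the 2'-OH of an (αR,βS)-chalcone epoxide opens the epoxide 6-endo at the benzylic carbon with inversion, giving the (2R,3R)-trans-dihydroflavonol; the three MOM ethers are removed in the same acid step.
2. The epoxide comes from the tris-MOM (E)-chalcone by poly-L-leucine (Juliá–Colonna) epoxidation, which sets both stereocentres and leaves the prenyl olefins untouched.
3. Key C–C bond: Cα–Cβ of the chalcone, made by Claisen–Schmidt aldol condensation of a ring A acetophenone with a ring B benzaldehyde.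
4. Each fragment receives its prenyl group by Stille coupling of an aryl iodide (ring A: resacetophenone → 4-O-MOM → 5-iodo → 2-O-MOM; ring B: 4-hydroxy-3-iodobenzaldehyde → MOM ether).
5. Rings A and B are bought as aromatics; only ring C is constructed.

Assumption: 4-hydroxy-3-iodobenzaldehyde, tributyl(3-methylbut-2-en-1-yl)stannane and immobilised poly-L-leucine are taken as catalogue items; the target SMILES is read as the (2R,3R)-trans isomer.

**Route**

Step 1
Reactants: 1 1-(2,4-dihydroxyphenyl)ethanone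
Product: 2 1-[2-hydroxy-4-(methoxymethoxy)phenyl]ethanone
Conditions: MOMCl (1.1 equiv), K2CO3 (1.5 equiv), acetone, 0 °C → rt
Reagents that add atoms: chloromethyl methyl ether (MOMCl), COCCl
Why: Williamson-type O-alkylation; the 2-OH is hydrogen-bonded to the acetyl C=O and much less reactive, so only the 4-OH is protected.

Step 2
Reactants: 2 1-[2-hydroxy-4-(methoxymethoxy)phenyl]ethanone
Product: 3 1-[2-hydroxy-5-iodo-4-(methoxymethoxy)phenyl]ethanone
Conditions: BnMe3N+ ICl2− (1.05 equiv), NaHCO3 (3 equiv), CH2Cl2–MeOH, rt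
Reagents that add atoms: benzyltrimethylammonium dichloroiodate, C[N+](C)(C)Cc1ccccc1.Cl[I-]Cl
Why: Electrophilic aromatic iodination goes para to the free 2-OH (C5, also ortho to the OMOM), while C3 between the two oxygens is shielded; NaHCO3 takes up HCl so the MOM acetal survives.

Step 3
Reactants: 3 1-[2-hydroxy-5-iodo-4-(methoxymethoxy)phenyl]ethanone
Product: 4 1-[5-iodo-2,4-bis(methoxymethoxy)phenyl]ethanone
Conditions: NaH (1.2 equiv), MOMCl (1.3 equiv), DMF, 0 °C → rt
Reagents that add atoms: chloromethyl methyl ether (MOMCl), COCCl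
Why: Williamson-type O-alkylation of the chelated phenol needs the irreversible base NaH; the phenoxide is alkylated far faster than any ketone enolate when only a slight excess of base is used.

Step 4
Reactants: 4 1-[5-iodo-2,4-bis(methoxymethoxy)phenyl]ethanone
Product: 5 1-[2,4-bis(methoxymethoxy)-5-(3-methylbut-2-en-1-yl)phenyl]ethanone
Conditions: tributyl(3-methylbut-2-en-1-yl)stannane (1.3 equiv), Pd(PPh3)4 (5 mol%), degassed DMF, 90 °C
Reagents that add atoms: tributyl(3-methylbut-2-en-1-yl)stannane, CCCC[Sn](CCCC)(CCCC)CC=C(C)C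
Why: Stille coupling: oxidative addition of the aryl iodide to zerovalent palladium, transmetalation of the allylic stannane and reductive elimination at the unhindered CH2 terminus give the linear prenyl arene; ketone and MOM ethers are inert.

Step 5
Reactants: 6 4-hydroxy-3-iodobenzaldehyde
Product: 7 3-iodo-4-(methoxymethoxy)benzaldehyde
Conditions: MOMCl (1.2 equiv), K2CO3 (1.5 equiv), acetone, rt
Reagents that add atoms: chloromethyl methyl ether (MOMCl), COCCl
Why: Williamson-type O-alkylation of an acidic para-formyl phenol; the aldehyde is untouched under these mild basic conditions.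

Step 6
Reactants: 7 3-iodo-4-(methoxymethoxy)benzaldehyde
Product: 8 4-(methoxymethoxy)-3-(3-methylbut-2-en-1-yl)benzaldehyde
Conditions: tributyl(3-methylbut-2-en-1-yl)stannane (1.3 equiv), Pd(PPh3)4 (5 mol%), degassed DMF, 90 °C
Reagents that add atoms: tributyl(3-methylbut-2-en-1-yl)stannane, CCCC[Sn](CCCC)(CCCC)CC=C(C)C
Why: Stille coupling as in step 4; aldehydes are fully tolerated and the linear prenyl isomer results from reductive elimination at the primary allyl terminus.

Step 7
Reactants: 5 1-[2,4-bis(methoxymethoxy)-5-(3-methylbut-2-en-1-yl)phenyl]ethanone; 8 4-(methoxymethoxy)-3-(3-methylbut-2-en-1-yl)benzaldehyde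
Product: 10 (E)-1-[2,4-bis(methoxymethoxy)-5-(3-methylbut-2-en-1-yl)phenyl]-3-[4-(methoxymethoxy)-3-(3-methylbut-2-en-1-yl)phenyl]prop-2-en-1-one, via β-hydroxy ketone aldol adduct 9 (not isolated)
Conditions: KOH (4 equiv, 50% aq.), EtOH, rt, 24–48 h
Reagents that add atoms: none
Why: Claisen–Schmidt (crossed aldol) condensation: only ketone 5 can enolise, aldehyde 8 is the only electrophile, and E1cB dehydration of aldol 9 gives the conjugated (E)-enone; MOM ethers and prenyl groups are stable to hydroxide.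

Step 8
Reactants: 10 (E)-1-[2,4-bis(methoxymethoxy)-5-(3-methylbut-2-en-1-yl)phenyl]-3-[4-(methoxymethoxy)-3-(3-methylbut-2-en-1-yl)phenyl]prop-2-en-1-one
Product: 11 [2,4-bis(methoxymethoxy)-5-(3-methylbut-2-en-1-yl)phenyl][(2R,3S)-3-[4-(methoxymethoxy)-3-(3-methylbut-2-en-1-yl)phenyl]oxiran-2-yl]methanone (trans, αR,βS)
Conditions: immobilised poly-L-leucine, urea–H2O2 (1.5 equiv), DBU (1.5 equiv), THF, rt
Reagents that add atoms: urea–hydrogen peroxide adduct, OO.NC(N)=O
Why: Juliá–Colonna epoxidation (asymmetric Weitz–Scheffer): hydroperoxide adds to the enone β-carbon on the face set by the poly-L-leucine helix and the enolate closes to the trans-(αR,βS) epoxide, fixing both stereocentres, while the electron-rich prenyl olefins do not react with a nucleophilic oxidant.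

Step 9
Reactants: 11 [2,4-bis(methoxymethoxy)-5-(3-methylbut-2-en-1-yl)phenyl][(2R,3S)-3-[4-(methoxymethoxy)-3-(3-methylbut-2-en-1-yl)phenyl]oxiran-2-yl]methanone
Product: 13 (2R,3R)-3,7-dihydroxy-2-[4-hydroxy-3-(3-methylbut-2-en-1-yl)phenyl]-6-(3-methylbut-2-en-1-yl)-2,3-dihydro-4H-chromen-4-one (lespeflorin B1), via tris-phenol epoxy ketone 12 (not isolated)
Conditions: 3 M HCl in MeOH–THF (4:1), 45 °C, 1–2 h, monitored by TLC
Reagents that add atoms: none
Why: Acid-catalysed acetal methanolysis removes the three MOM groups and the freed 2'-OH opens the protonated epoxide 6-endo at the p-oxybenzylic carbon with inversion (Cβ S → C2 R) while Cα is untouched (→ C3 R), giving the thermodynamically preferred 2,3-trans dihydroflavonol; the short, mild treatment spares the o-prenylphenols.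

**Compound list**
1 | 1-(2,4-dihydroxyphenyl)ethanone | CC(=O)c1ccc(O)cc1O | starting material
2 | 1-[2-hydroxy-4-(methoxymethoxy)phenyl]ethanone | CC(=O)c1ccc(OCOC)cc1O | intermediate
3 | 1-[2-hydroxy-5-iodo-4-(methoxymethoxy)phenyl]ethanone | CC(=O)c1cc(I)c(OCOC)cc1O | intermediate
4 | 1-[5-iodo-2,4-bis(methoxymethoxy)phenyl]ethanone | CC(=O)c1cc(I)c(OCOC)cc1OCOC | intermediate
5 | 1-[2,4-bis(methoxymethoxy)-5-(3-methylbut-2-en-1-yl)phenyl]ethanone | CC(=O)c1cc(CC=C(C)C)c(OCOC)cc1OCOC | intermediate
6 | 4-hydroxy-3-iodobenzaldehyde | O=Cc1ccc(O)c(I)c1 | starting material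
7 | 3-iodo-4-(methoxymethoxy)benzaldehyde | O=Cc1ccc(OCOC)c(I)c1 | intermediate
8 | 4-(methoxymethoxy)-3-(3-methylbut-2-en-1-yl)benzaldehyde | O=Cc1ccc(OCOC)c(CC=C(C)C)c1 | intermediate
9 | 1-[2,4-bis(methoxymethoxy)-5-(3-methylbut-2-en-1-yl)phenyl]-3-hydroxy-3-[4-(methoxymethoxy)-3-(3-methylbut-2-en-1-yl)phenyl]propan-1-one (racemic aldol adduct) | COCOc1cc(OCOC)c(CC=C(C)C)cc1C(=O)CC(O)c1ccc(OCOC)c(CC=C(C)C)c1 | intermediate (not isolated)
10 | (E)-1-[2,4-bis(methoxymethoxy)-5-(3-methylbut-2-en-1-yl)phenyl]-3-[4-(methoxymethoxy)-3-(3-methylbut-2-en-1-yl)phenyl]prop-2-en-1-one | COCOc1cc(OCOC)c(CC=C(C)C)cc1C(=O)/C=C/c1ccc(OCOC)c(CC=C(C)C)c1 | intermediate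
11 | [2,4-bis(methoxymethoxy)-5-(3-methylbut-2-en-1-yl)phenyl][(2R,3S)-3-[4-(methoxymethoxy)-3-(3-methylbut-2-en-1-yl)phenyl]oxiran-2-yl]methanone | COCOc1cc(OCOC)c(CC=C(C)C)cc1C(=O)[C@@H]1O[C@H]1c1ccc(OCOC)c(CC=C(C)C)c1 | intermediate
12 | [2,4-dihydroxy-5-(3-methylbut-2-en-1-yl)phenyl][(2R,3S)-3-[4-hydroxy-3-(3-methylbut-2-en-1-yl)phenyl]oxiran-2-yl]methanone | Oc1cc(O)c(CC=C(C)C)cc1C(=O)[C@@H]1O[C@H]1c1ccc(O)c(CC=C(C)C)c1 | intermediate (not isolated)
13 | (2R,3R)-3,7-dihydroxy-2-[4-hydroxy-3-(3-methylbut-2-en-1-yl)phenyl]-6-(3-methylbut-2-en-1-yl)-2,3-dihydro-4H-chromen-4-one (lespeflorin B1) | CC(C)=CCc1cc([C@H]2Oc3cc(O)c(CC=C(C)C)cc3C(=O)[C@@H]2O)ccc1O | target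

**Summary**
Total steps: 9. Longest linear sequence: 7 (steps 1, 2, 3, 4, 7, 8, 9).

**Three steps most likely to fail**

Step 9 (acid deprotection and ring closure). Risks are acid-induced chroman formation from the o-prenylphenols, methanol capture of the benzylic cation and some cis isomer.

Step 8 (asymmetric epoxidation). The ortho-substituted, electron-rich enone may react slowly or with only moderate enantiomeric excess. The fallback replaces asymmetric catalysis by resolution and sets out from 10. Plain Weitz–Scheffer epoxidation (30% H2O2, NaOH, MeOH–THF, 0 °C → rt) gives the racemic trans-epoxy ketone F1. The acid treatment of step 9 converts it into the racemic trans-dihydroflavonol F2. Preparative chiral HPLC on an amylose tris(3,5-dimethylphenylcarbamate) phase then delivers the (2R,3R) enantiomer, coming back to the route at 13.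

Step 4 (Stille prenylation of the ring A iodide). Risks are prenyl/reverse-prenyl mixtures, protodestannylation and sluggish coupling next to the OMOM group. The fallback installs the side chain in two stages and sets out from 4. Suzuki–Miyaura coupling with allylboronic acid pinacol ester (Pd(dppf)Cl2, CsF, THF, 70 °C) gives 1-[2,4-bis(methoxymethoxy)-5-(prop-2-en-1-yl)phenyl]ethanone F3. Olefin cross-metathesis with excess 2-methylbut-2-ene (second-generation Grubbs catalyst, CH2Cl2, 40 °C) then converts allyl into prenyl, coming back to the route at 5.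

**Further compounds**
F1 | step 8 | racemic trans-epoxy ketone (1:1 mixture of 11 and its (2S,3R) enantiomer; SMILES of that enantiomer) | COCOc1cc(OCOC)c(CC=C(C)C)cc1C(=O)[C@H]1O[C@@H]1c1ccc(OCOC)c(CC=C(C)C)c1
F2 | step 8 | racemic trans-dihydroflavonol (1:1 mixture of 13 and its (2S,3S) enantiomer; SMILES of that enantiomer) | CC(C)=CCc1cc([C@@H]2Oc3cc(O)c(CC=C(C)C)cc3C(=O)[C@H]2O)ccc1O
F3 | step 4 | 1-[2,4-bis(methoxymethoxy)-5-(prop-2-en-1-yl)phenyl]ethanone | CC(=O)c1cc(CC=C)c(OCOC)cc1OCOC
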